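# Proposed total synthesis of Erypoegin F by an aromatising benzofuran annulation on a cyclohexane-1,3-dione

## Analysis of the target

Erypoegin F is a 2-arylbenzofuran-3-carbaldehyde. Ring A is the benzo ring (C3a, C4, C5, C6, C7, C7a), ring B the furan (O1, C2, C3, C3a, C7a), and ring C the 2,4-dihydroxyphenyl group (C1′–C6′) on C2; the formyl group sits on C3. There is no stereocentre and the prenyl double bond has no geometry, so the problem is one of regiochemistry and functional-group tolerance only.

The defining feature is the contiguous array on ring A: C7a–O1, C7–prenyl, C6–OMe, then unsubstituted C5 and C4, and C3a carrying C3. The prenyl group lies between two oxygens that are differentiated, one in the furan and one methylated. This array is the substitution pattern of a 2-alkylcyclohexane-1,3-dione: C7 is the carbon between the carbonyls, C7a and C6 are the carbonyl carbons, C3a is an α′ carbon, and C4/C5 are the remaining methylenes. In the dione each position is addressed by enolate chemistry with no regiochemical competition, whereas on a benzene ring the four neighbouring substituents need successive directed metalations.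

The sensitive groups are:
- the prenyl alkene (strong acid, electrophilic oxidants, hydrogenation);
- the C3 aldehyde, a vinylogous formate next to the 2′-OH (cyclic acetal formation in acidic alcohols, ring opening and deformylation in hot base);
- the electron-rich ring C, whose two phenols must be released at the end without touching the aryl methyl ether.

The synthesis is hard because ring A is tetrasubstituted, C3 needs a one-carbon unit, and the prenyl group must survive every step.

## Retrosynthetic reasoning

**15 ⇒ 14 (O–Si bonds).** The two phenols of ring C are released last from the bis-silyl ether 14. Fluoride-labile silyl ethers are chosen because their removal needs neither acid (prenyl, lactol-type acetals) nor strong base (opening of the vinylogous formate) and leaves the methyl ether alone.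

**14 ⇒ 13 (C3–CHO bond).** C3 of 13 is the β-carbon of the O1–C2=C3 enol ether and the only such position, so the formyl group is put on by a Vilsmeier–Haack reaction. The cut is made here and not earlier because an electrophile that already carried the aldehyde carbon would give the ring-A phenol two carbonyls to close on (3-aroyl versus 3-formyl benzofuran).

**13 ⇒ 3 + 7 (C3a–C3 and O1–C2 bonds, ring A taken back to a cyclohexenone).** This is the key disconnection. Ring B is opened at both bonds and ring A is de-aromatised to the vinylogous ester 3. The aldehyde carbon of glyoxal 7 becomes C3, its ketone carbon becomes C2, and the ring carbonyl oxygen of 3 becomes O1. The oxidation levels match: the aldol adduct of 3 and 7 needs only two dehydrations and tautomerisations to become the benzofuran, so no oxidant is required. Forward, the sequence is α′-aldol addition (enolate 8 to aldolate 9), activation and elimination (10 to 11), isoaromatisation (11 to 12) and cyclodehydration (12 to 13), run as one operation. The gain is that the substitution pattern of ring A is fixed by the dione and cannot come out wrong.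

**7 ⇒ 5 ⇒ 4 (C–H oxidation, O–Si bonds).** The glyoxal is the Riley oxidation product of methyl ketone 5, released from its hydrate 6 by azeotropic drying. Ketone 5 is the bis-silyl ether of commercial 4.

**3 ⇒ 2 ⇒ 1 (O–Me bond, C7–prenyl bond).** Vinylogous ester 3 is the O-methylation product of dione 2. The two carbonyls of 2 are equivalent, so the two oxygens are differentiated without a selectivity problem. Dione 2 is the C-prenylation product of commercial 1 at the doubly activated carbon, which later becomes the hindered C7 between two oxygens.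

## Alternatives that were turned down

**Alternative 1:** The textbook route cuts O1–C2 on an intact ring A and adds the formyl group afterwards. The forward key step is a Sonogashira coupling of iodophenol A1 with arylacetylene A2 (PdCl2(PPh3)2, CuI, amine) with 5-endo-dig closure of the phenol onto the alkyne, giving 13, followed by the same formylation. It was turned down because the key step closes only ring B. All the difficulty moves into A1, a benzene ring with four different contiguous substituents (I, OH, prenyl, OMe). A1 would need protection of a resorcinol monoether, lithiation–prenylation between the oxygens, a second regioselective functionalisation for iodine (where the position next to the methoxy group competes) and deprotection, about five to six steps; A2 needs about three more. The count is near eleven steps with no gain in certainty at the formylation.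

**Alternative 2:** The 1,2-aryl shift route cuts the C3–C3a bond as a migration of ring A in a chalcone. Forward, chalcone A3 is treated with a hypervalent iodine oxidant such as PhI(OAc)2 in an alcohol to give the rearranged β-ketoacetal A4. Acid then removes the acetal-type protecting groups and closes ring B by attack of the ring-A phenol on the ring-C ketone, giving 15 with the C3 aldehyde already in place. It was turned down for four reasons:
- the trivalent iodine (or trivalent thallium) electrophile should add to the electron-rich prenyl alkene of A3 faster than to the electron-poor enone, so the prenyl group could not be carried;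
- closure of A4 is ambiguous, since attack on the acetal carbon gives the 3-aroyl isomer;
- the acid stage exposes a free phenol ortho to the prenyl group before the furan is closed, which invites chroman formation;
- the aldehyde half of A3 is again a contiguously tetrasubstituted benzene.

**Alternative 3:** The lactone route reads the 2′-OH/C3–CHO pair as the open form of a lactol and cuts back to coumestan A5. Forward, the bis(2-hydroxyaryl)acetylene A6 undergoes carbonylative double cyclisation with a divalent palladium catalyst such as PdI2 (oxypalladation closes ring B, carbonyl insertion, capture of the acyl by the second phenol) to give A5; hydride half-reduction of the lactone and desilylation then give 15. It was turned down for three reasons: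
- in A6 either phenol can perform the 5-endo oxypalladation, so the isomer with rings A and C exchanged is expected as well;
- half-reduction of a phenyl ester is hard to stop, because the tetrahedral intermediate collapses with loss of phenoxide and the aldehyde is reduced further, so a reduction–reoxidation pair would be needed;
- A6 again requires A1, giving well over ten steps.

Key step: step 5

## Route

Assumption: compounds 9 and 10 form as diastereomer mixtures and 11 as a mixture of double-bond isomers. All of these stereo elements are erased in 12, so their SMILES carry no descriptors. Compound 15 is written as the open hydroxy aldehyde.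

Step 1
Reactants: 1 cyclohexane-1,3-dione
Product: 2 2-(3-methylbut-2-en-1-yl)cyclohexane-1,3-dione
Conditions: prenyl bromide, KOH, H2O, 0 °C → rt
Reagents that add atoms: 1-bromo-3-methylbut-2-ene (prenyl bromide), CC(C)=CCBr
Why: C-alkylation of the dione enolate with an allylic halide in water, where hydrogen bonding to the enolate oxygens favours attack through carbon; this places the prenyl group on the future C7 before any aromatic ring exists.

Step 2
Reactants: 2 2-(3-methylbut-2-en-1-yl)cyclohexane-1,3-dione
Product: 3 3-methoxy-2-(3-methylbut-2-en-1-yl)cyclohex-2-en-1-one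
Conditions: Me2SO4, K2CO3, acetone, reflux
Reagents that add atoms: dimethyl sulfate, COS(=O)(=O)OC
Why: O-methylation of a 2-substituted 1,3-dione with a hard electrophile gives the vinylogous ester; the two carbonyls are equivalent, so only one product can form, and the acid-free conditions spare the prenyl group.

Step 3
Reactants: 4 1-(2,4-dihydroxyphenyl)ethan-1-one
Product: 5 1-{2,4-bis[(triisopropylsilyl)oxy]phenyl}ethan-1-one
Conditions: TIPSOTf, 2,6-lutidine, CH2Cl2, 0 °C → rt
Reagents that add atoms: triisopropylsilyl trifluoromethanesulfonate, CC(C)[Si](OS(=O)(=O)C(F)(F)F)(C(C)C)C(C)C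
Why: Silylation of both phenols with the silyl triflate, which is reactive enough for the hydrogen-bonded ortho hydroxyl; the bulky silyl ethers tolerate enolates, amidine base and sulfonic acid and later shield C3′ and C5′.

Step 4
Reactants: 5 1-{2,4-bis[(triisopropylsilyl)oxy]phenyl}ethan-1-one
Product: 7 2-{2,4-bis[(triisopropylsilyl)oxy]phenyl}-2-oxoacetaldehyde, via glyoxal hydrate 6 (not isolated)
Conditions: SeO2, 1,4-dioxane–H2O (30:1), 95 °C; filtration; azeotropic drying with PhMe
Reagents that add atoms: selenium dioxide, O=[Se]=O
Why: Riley oxidation of an aryl methyl ketone to the aryl glyoxal; the hydrate formed in the wet medium is dehydrated by azeotropic distillation so that the free aldehyde is available for the enolate in step 5.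

Step 5
Reactants: 3 3-methoxy-2-(3-methylbut-2-en-1-yl)cyclohex-2-en-1-one; 7 2-{2,4-bis[(triisopropylsilyl)oxy]phenyl}-2-oxoacetaldehyde
Product: 13 2-{2,4-bis[(triisopropylsilyl)oxy]phenyl}-6-methoxy-7-(3-methylbut-2-en-1-yl)-1-benzofuran, via lithium enolate 8 (not isolated), via lithium aldolate 9 (not isolated), via aldol mesylate 10 (not isolated), via ene-dione 11 (not isolated), via phenol ketone 12 (not isolated)
Conditions: LiN(iPr)2, THF, −78 °C; 7, −78 °C; MsCl, −78 → 0 °C; DBU, 0 °C → rt; then TsOH·H2O (excess over DBU), PhMe, 50 °C
Reagents that add atoms: none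
Why: Kinetic deprotonation of vinylogous ester 3 at C6 gives the cross-conjugated enolate 8 (Stork–Danheiser type), which adds to the aldehyde carbon of 7, the more electrophilic of its two carbonyls, and aldolate 9 is trapped as mesylate 10. DBU then causes E1cB loss of methanesulfonate to ene-dione 11 and moves the exocyclic double bond into the ring by deprotonation at C5 and reprotonation next to the aryl ketone; the resulting cyclohexa-2,5-dienone tautomerises at once to phenol 12, so ring A becomes aromatic without an oxidant because the aldehyde oxidation level of 7 supplies the unsaturation. Acidification closes ring B: the new phenol oxygen adds to the aryl ketone (5-exo-trig hemiketal formation) and dehydration through the oxocarbenium ion stabilised by O1 and ring C gives the aromatic furan. The closest known reaction types are the α′-aldol chemistry of 3-alkoxycyclohexenones, the isoaromatisation of 6-alkylidenecyclohex-2-enones to 2-alkylphenols, and the acid cyclodehydration of 2-hydroxybenzyl aryl ketones to 2-arylbenzofurans, here run in one flask. The carbon that becomes C3a is fixed by kinetic α′-deprotonation at −78 °C (the thermodynamic γ-deprotonation at C4 is avoided), O1 can only be the former ring carbonyl oxygen, and the prenyl and methoxy positions were set in 2 and 3, so the pattern of ring A is unambiguous. No stereocentre survives, since the two centres of 9 and 10 and the geometry of 11 are erased on the way to 12. The selectivity needed in the acid stage is furan closure over addition of the phenol to the prenyl alkene; it is secured because the hemiketal can form before acid is added and its dehydration to an aromatic ring needs only mild acid at 50 °C, where protonation of a trisubstituted alkene should be slow.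

Step 6
Reactants: 13 2-{2,4-bis[(triisopropylsilyl)oxy]phenyl}-6-methoxy-7-(3-methylbut-2-en-1-yl)-1-benzofuran
Product: 14 2-{2,4-bis[(triisopropylsilyl)oxy]phenyl}-6-methoxy-7-(3-methylbut-2-en-1-yl)-1-benzofuran-3-carbaldehyde
Conditions: POCl3, DMF, 0 → 40 °C; then aq. NaOAc
Reagents that add atoms: N,N-dimethylformamide, CN(C)C=O; water, O
Why: Vilsmeier–Haack formylation at C3, the β-carbon of the O1–C2=C3 enol ether, whose attack gives a C2 cation stabilised by O1 and by the donor-substituted ring C; C3′ and C5′ are flanked by the bulky silyl ethers and C5 of ring A is only an anisole-type position, so C3 should react first with the weak chloroiminium electrophile.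

Step 7
Reactants: 14 2-{2,4-bis[(triisopropylsilyl)oxy]phenyl}-6-methoxy-7-(3-methylbut-2-en-1-yl)-1-benzofuran-3-carbaldehyde
Product: 15 Erypoegin F, 2-(2,4-dihydroxyphenyl)-6-methoxy-7-(3-methylbut-2-en-1-yl)-1-benzofuran-3-carbaldehyde
Conditions: n-Bu4NF, AcOH, THF, 0 °C
Reagents that add atoms: none
Why: Fluoride cleavage of the two aryl silyl ethers, buffered with acetic acid so that the released phenoxides are protonated and the vinylogous formate is not exposed to base; the prenyl group, aldehyde and methyl ether are inert.

## Compound list

1 | cyclohexane-1,3-dione | O=C1CCCC(=O)C1 | starting material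
2 | 2-(3-methylbut-2-en-1-yl)cyclohexane-1,3-dione | CC(C)=CCC1C(=O)CCCC1=O | intermediate
3 | 3-methoxy-2-(3-methylbut-2-en-1-yl)cyclohex-2-en-1-one | COC1=C(CC=C(C)C)C(=O)CCC1 | intermediate
4 | 1-(2,4-dihydroxyphenyl)ethan-1-one | CC(=O)c1ccc(O)cc1O | starting material
5 | 1-{2,4-bis[(triisopropylsilyl)oxy]phenyl}ethan-1-one | CC(=O)c1ccc(O[Si](C(C)C)(C(C)C)C(C)C)cc1O[Si](C(C)C)(C(C)C)C(C)C | intermediate
6 | 2,2-dihydroxy-1-{2,4-bis[(triisopropylsilyl)oxy]phenyl}ethan-1-one (glyoxal hydrate) | OC(O)C(=O)c1ccc(O[Si](C(C)C)(C(C)C)C(C)C)cc1O[Si](C(C)C)(C(C)C)C(C)C | intermediate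
7 | 2-{2,4-bis[(triisopropylsilyl)oxy]phenyl}-2-oxoacetaldehyde | O=CC(=O)c1ccc(O[Si](C(C)C)(C(C)C)C(C)C)cc1O[Si](C(C)C)(C(C)C)C(C)C | intermediate
8 | lithium 5-methoxy-6-(3-methylbut-2-en-1-yl)cyclohexa-1,5-dien-1-olate | [Li+].[O-]C1=CCCC(OC)=C1CC=C(C)C | intermediate
9 | lithium 1-[4-methoxy-3-(3-methylbut-2-en-1-yl)-2-oxocyclohex-3-en-1-yl]-2-oxo-2-{2,4-bis[(triisopropylsilyl)oxy]phenyl}ethan-1-olate (diastereomer mixture) | [Li+].[O-]C(C1CCC(OC)=C(CC=C(C)C)C1=O)C(=O)c1ccc(O[Si](C(C)C)(C(C)C)C(C)C)cc1O[Si](C(C)C)(C(C)C)C(C)C | intermediate
10 | 1-[4-methoxy-3-(3-methylbut-2-en-1-yl)-2-oxocyclohex-3-en-1-yl]-2-oxo-2-{2,4-bis[(triisopropylsilyl)oxy]phenyl}ethyl methanesulfonate (diastereomer mixture) | CS(=O)(=O)OC(C1CCC(OC)=C(CC=C(C)C)C1=O)C(=O)c1ccc(O[Si](C(C)C)(C(C)C)C(C)C)cc1O[Si](C(C)C)(C(C)C)C(C)C | intermediate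
11 | 3-methoxy-2-(3-methylbut-2-en-1-yl)-6-(2-oxo-2-{2,4-bis[(triisopropylsilyl)oxy]phenyl}ethylidene)cyclohex-2-en-1-one (mixture of double-bond isomers) | COC1=C(CC=C(C)C)C(=O)C(=CC(=O)c2ccc(O[Si](C(C)C)(C(C)C)C(C)C)cc2O[Si](C(C)C)(C(C)C)C(C)C)CC1 | intermediate
12 | 2-[2-hydroxy-4-methoxy-3-(3-methylbut-2-en-1-yl)phenyl]-1-{2,4-bis[(triisopropylsilyl)oxy]phenyl}ethan-1-one | COc1ccc(CC(=O)c2ccc(O[Si](C(C)C)(C(C)C)C(C)C)cc2O[Si](C(C)C)(C(C)C)C(C)C)c(O)c1CC=C(C)C | intermediate
13 | 2-{2,4-bis[(triisopropylsilyl)oxy]phenyl}-6-methoxy-7-(3-methylbut-2-en-1-yl)-1-benzofuran | COc1ccc2cc(-c3ccc(O[Si](C(C)C)(C(C)C)C(C)C)cc3O[Si](C(C)C)(C(C)C)C(C)C)oc2c1CC=C(C)C | intermediate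
14 | 2-{2,4-bis[(triisopropylsilyl)oxy]phenyl}-6-methoxy-7-(3-methylbut-2-en-1-yl)-1-benzofuran-3-carbaldehyde | COc1ccc2c(C=O)c(-c3ccc(O[Si](C(C)C)(C(C)C)C(C)C)cc3O[Si](C(C)C)(C(C)C)C(C)C)oc2c1CC=C(C)C | intermediate
15 | Erypoegin F, 2-(2,4-dihydroxyphenyl)-6-methoxy-7-(3-methylbut-2-en-1-yl)-1-benzofuran-3-carbaldehyde | COc1ccc2c(C=O)c(-c3ccc(O)cc3O)oc2c1CC=C(C)C | target

## Step count and least certain steps

Total step count: 7. Longest linear sequence: 5 steps (1 → 2 → 3 → 13 → 14 → 15, steps 1, 2, 5, 6, 7; the arm from 4 through steps 3, 4, 5, 6, 7 is equally long).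

**Step 5 (key step).** The most likely failure is that the ene-dione oligomerises by Michael addition, or adds DBU, faster than its double bond isomerises into the ring. In the acid stage, protonation of the prenyl alkene and capture by the new phenol could compete with furan closure. Incompletely dried glyoxal would quench the enolate.

The fallback separates bond formation from aromatisation. It sets out from 3 and 5 and returns at 13. Ketone 5 is brominated (PhNMe3Br3, THF) to 2-bromo-1-{2,4-bis[(triisopropylsilyl)oxy]phenyl}ethan-1-one F1. The lithium enolate 8 of 3 is alkylated with F1 to the 1,4-diketone 6-(2-{2,4-bis[(triisopropylsilyl)oxy]phenyl}-2-oxoethyl)-3-methoxy-2-(3-methylbut-2-en-1-yl)cyclohex-2-en-1-one F2. Paal–Knorr closure (TsOH, PhMe, 60 °C) gives 2-{2,4-bis[(triisopropylsilyl)oxy]phenyl}-6-methoxy-7-(3-methylbut-2-en-1-yl)-4,5-dihydro-1-benzofuran F3, and dehydrogenation of C4–C5 with DDQ (PhMe, rt) gives 13.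

**Step 6.** C3 is crowded by the twisted, ortho-silyloxy ring C, so the weak chloroiminium electrophile may react slowly. At the temperature then needed it, or the HCl set free, may attack the prenyl double bond; formylation at C5 or C5′ and loss of a silyl ether are further possibilities.

The fallback reverses the polarity at C3. It sets out from 13 and returns at 14. Iodination with N-iodosuccinimide (MeCN–CH2Cl2, −20 °C) gives 2-{2,4-bis[(triisopropylsilyl)oxy]phenyl}-3-iodo-6-methoxy-7-(3-methylbut-2-en-1-yl)-1-benzofuran F4. Iodine–magnesium exchange with i-PrMgCl·LiCl (THF, −40 °C) gives chloro{2-{2,4-bis[(triisopropylsilyl)oxy]phenyl}-6-methoxy-7-(3-methylbut-2-en-1-yl)-1-benzofuran-3-yl}magnesium F5, which is quenched with DMF to give 14.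

**Step 4.** Hot aqueous selenous acid may cleave the silyl ether ortho to the ketone, the oxidation may run on to the arylglyoxylic acid, and dehydration of the hydrate may be incomplete.

The fallback makes the glyoxal by cleavage of a C=C bond under neutral, anhydrous conditions. It sets out from 5 and returns at 7. Condensation of 5 with Me2NCH(OMe)2 (100 °C) gives (E)-3-(dimethylamino)-1-{2,4-bis[(triisopropylsilyl)oxy]phenyl}prop-2-en-1-one F6. Ozonolysis of its enamine double bond (O3, CH2Cl2, −78 °C; Me2S) gives 7 directly in anhydrous form.

## Further compounds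

F1 | step 5 | 2-bromo-1-{2,4-bis[(triisopropylsilyl)oxy]phenyl}ethan-1-one | O=C(CBr)c1ccc(O[Si](C(C)C)(C(C)C)C(C)C)cc1O[Si](C(C)C)(C(C)C)C(C)C
F2 | step 5 | 6-(2-{2,4-bis[(triisopropylsilyl)oxy]phenyl}-2-oxoethyl)-3-methoxy-2-(3-methylbut-2-en-1-yl)cyclohex-2-en-1-one (racemic) | COC1=C(CC=C(C)C)C(=O)C(CC(=O)c2ccc(O[Si](C(C)C)(C(C)C)C(C)C)cc2O[Si](C(C)C)(C(C)C)C(C)C)CC1
F3 | step 5 | 2-{2,4-bis[(triisopropylsilyl)oxy]phenyl}-6-methoxy-7-(3-methylbut-2-en-1-yl)-4,5-dihydro-1-benzofuran | COC1=C(CC=C(C)C)c2oc(-c3ccc(O[Si](C(C)C)(C(C)C)C(C)C)cc3O[Si](C(C)C)(C(C)C)C(C)C)cc2CC1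
F4 | step 6 | 2-{2,4-bis[(triisopropylsilyl)oxy]phenyl}-3-iodo-6-methoxy-7-(3-methylbut-2-en-1-yl)-1-benzofuran | COc1ccc2c(I)c(-c3ccc(O[Si](C(C)C)(C(C)C)C(C)C)cc3O[Si](C(C)C)(C(C)C)C(C)C)oc2c1CC=C(C)C
F5 | step 6 | chloro{2-{2,4-bis[(triisopropylsilyl)oxy]phenyl}-6-methoxy-7-(3-methylbut-2-en-1-yl)-1-benzofuran-3-yl}magnesium | COc1ccc2c([Mg]Cl)c(-c3ccc(O[Si](C(C)C)(C(C)C)C(C)C)cc3O[Si](C(C)C)(C(C)C)C(C)C)oc2c1CC=C(C)C
F6 | step 4 | (E)-3-(dimethylamino)-1-{2,4-bis[(triisopropylsilyl)oxy]phenyl}prop-2-en-1-one | CN(C)/C=C/C(=O)c1ccc(O[Si](C(C)C)(C(C)C)C(C)C)cc1O[Si](C(C)C)(C(C)C)C(C)C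
A1 | alternative 1 | 6-iodo-3-methoxy-2-(3-methylbut-2-en-1-yl)phenol | COc1ccc(I)c(O)c1CC=C(C)C
A2 | alternative 1 | 1-ethynyl-2,4-bis[(triisopropylsilyl)oxy]benzene | C#Cc1ccc(O[Si](C(C)C)(C(C)C)C(C)C)cc1O[Si](C(C)C)(C(C)C)C(C)C
A3 | alternative 2 | (E)-1-[2,4-bis(methoxymethoxy)phenyl]-3-[4-methoxy-2-(methoxymethoxy)-3-(3-methylbut-2-en-1-yl)phenyl]prop-2-en-1-one | COCOc1ccc(C(=O)/C=C/c2ccc(OC)c(CC=C(C)C)c2OCOC)c(OCOC)c1
A4 | alternative 2 | 1-[2,4-bis(methoxymethoxy)phenyl]-3,3-dimethoxy-2-[4-methoxy-2-(methoxymethoxy)-3-(3-methylbut-2-en-1-yl)phenyl]propan-1-one (racemic) | COCOc1ccc(C(=O)C(C(OC)OC)c2ccc(OC)c(CC=C(C)C)c2OCOC)c(OCOC)c1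
A5 | alternative 3 | 9-methoxy-10-(3-methylbut-2-en-1-yl)-3-[(triisopropylsilyl)oxy]-6H-[1]benzofuro[3,2-c]chromen-6-one | COc1ccc2c(oc3c2c(=O)oc2cc(O[Si](C(C)C)(C(C)C)C(C)C)ccc32)c1CC=C(C)C
A6 | alternative 3 | 6-({2-hydroxy-4-[(triisopropylsilyl)oxy]phenyl}ethynyl)-3-methoxy-2-(3-methylbut-2-en-1-yl)phenol | COc1ccc(C#Cc2ccc(O[Si](C(C)C)(C(C)C)C(C)C)cc2O)c(O)c1CC=C(C)C
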